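All runs come from a simulation with made-up constants, and the scatter is random.

A small charge of free catalyst, 7.9 mol% of the substrate, carries each of these flasks, so the useful measure is what that catalyst does per minute.

in all of them: free catalyst 7.9 mol%
- ash: substrate 41 mM; reagent 0.74 equiv; run made earlier
- elm: substrate 41 mM; reagent 1.7 equiv; run made earlier
- maple: substrate 20 mM; reagent 1.1 equiv; run made earlier
- flask: substrate 41 mM; reagent 1.10 equiv; time 3.0 min

- ash (time / min: target / %): 0.200: 9.0; 0.667: 24.9; 1.00: 33.2; 1.50: 43.3; 2.50: 60.1
- elm (time / min: target / %): 0.200: 9.1; 0.333: 13.2; 0.667: 24.3; 1.33: 41.0; 2.50: 61.0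
- maple (time / min: target / %): 0.200: 10.4; 0.667: 30.5; 1.00: 41.7; 1.50: 57.4; 2.50: 78.3

(standard deviation of a reading: 1 percentage point)

- amount of target in percent of the substrate charged, at 40 s, 1.5 min and 3.0 min

Between 1.50 min and 2.50 min, ash gained target at 2.13 /min. This is the turnover pace: the fraction of the charge gained as target per minute, divided by the catalyst loading, the usual turnover frequency. Elm, with 1.7 equiv of reagent against 0.74 equiv in ash, gives nearly the same pace over 1.33 min to 2.50 min, 2.16 /min. The flask, at 1.10 equiv with the substrate and loading of both, is therefore read on their curve.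

Maple looks nearly the same as the flask, with equal equivalents and loading, but its substrate charge is about half as large. Its pace is faster, 2.65 /min, and it stands at 78.3% at 2.50 min, so maple is no guide to the flask's course.

This reckoning takes 24.6% at 40 s from ash and elm, and 43.3% at 1.5 min from ash. From their mean of 60.5% at 2.50 min, their mean pace, taken as held, gives 69.0% at 3.0 min. Put back against the runs, that held pace is an assumption: maple's pace read 3.97 /min over 1.00 min to 1.50 min against the later 2.65 /min, and ash's read 2.56 /min against 2.13 /min, so 69.0% is a rough figure.

The forecast, holding that “the rate is essentially zero order in reagent”, gave 24.6%, 44% and 67%, the last lower than this reckoning.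

The flask gives 24.9%, 44.5% and 69.3%.

    catalyst intermediate B ⇌ by-product + catalyst intermediate C (K = 0.00410 M, k = 2.20 /s)
    catalyst intermediate D → free catalyst + target (k = 0.483 /s)
    2 free catalyst → spent catalyst (k = 9.65 /M/s)
    reagent → decomposition product (k = 8.45 × 10⁻⁶ /s)
    substrate + catalyst intermediate A → catalyst intermediate B (k = 846 /M/s)
    reagent + free catalyst ⇌ catalyst intermediate A (K = 61.6 /M, k = 887 /M/s)
    2 reagent → self-condensation product (k = 0.0761 /M/s)
    catalyst intermediate C → catalyst intermediate D (k = 0.265 /s)

Between 1.5 min and 3.0 min the flask ran at a turnover pace of 2.09 /min, close to ash's 2.13 /min and slower than maple's 2.65 /min, while catalyst intermediate B, the resting state, held 74.6% of the catalyst at 1.50 min and 79.3% at 3.00 min. Catalyst intermediate C held 15.7% and then 11.0%, so its step to catalyst intermediate D, with constant 0.265 /s, passed 2.50 /min at the first time and 1.75 /min at the second.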